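**Assumption:** the SMILES is read as the all-trans, C2-symmetric (2S,3R,4R,5S)-2,5-diaryl-3,4-bis(hydroxymethyl)tetrahydrofuran, and this is the isomer made. The route is a paper design, not experimentally verified.

## Retrosynthetic overview

1. Target 24 ⇐ global desilylation of tetra-TIPS tetrahydrofuran 23 ⇐ Et3SiH/BF3 reduction of 2-aryl lactol 22 (sets C5 of the THF).
2. Lactol 22 ⇐ late coupling of the aryllithium from bromide 21 with the all-trans γ-lactone 16.
3. Lactone 16 ⇐ trans-selective α-hydroxymethylation of a 4,5-trans lactone ⇐ Evans syn-aldol/lactonisation of succinyl imide 10 with aldehyde 5 (sets the other three stereocentres).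
4. Aldehyde 5 from p-cresol; imide 10 from L-valinol and succinic anhydride; bromide 21 from resorcinol.
5. Ring order: oxazolidinone (auxiliary, later removed) → γ-butyrolactone (step 8) → the same ring becomes the THF (steps 18–19). Both arenes come from the starting materials.

## Route

**Step 1**
Reactants: 1 p-cresol (4-methylphenol)
Product: 2 4-hydroxybenzaldehyde
Conditions: O2 (1 atm), CoCl2·6H2O (1 mol %), NaOH (3.5 equiv), MeOH, 60 °C; aq HCl
Reagents that add atoms: dioxygen, O=O
Why: Co-catalysed aerobic benzylic oxidation of the p-cresolate via its quinone methide, which stops at the aldehyde in basic methanol.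

**Step 2**
Reactants: 2 4-hydroxybenzaldehyde
Product: 3 3,5-dibromo-4-hydroxybenzaldehyde
Conditions: Br2 (2.1 equiv), NaOAc, AcOH, rt
Reagents that add atoms: bromine, BrBr
Why: electrophilic aromatic bromination at both positions ortho to OH (para blocked, and these are also meta to CHO).

**Step 3**
Reactants: 3 3,5-dibromo-4-hydroxybenzaldehyde
Product: 4 syringaldehyde (4-hydroxy-3,5-dimethoxybenzaldehyde)
Conditions: NaOMe (6 equiv), CuCl (0.2 equiv), DMF/MeOH, 110 °C; aq HCl
Reagents that add atoms: sodium methoxide, [Na+].[O-]C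
Why: Cu(I)-catalysed Ullmann-type methoxylation of both aryl bromides, which tolerates the phenoxide and the aldehyde.

**Step 4**
Reactants: 4 syringaldehyde
Product: 5 3,5-dimethoxy-4-(triisopropylsilyloxy)benzaldehyde
Conditions: TIPSCl, imidazole, DMAP (cat.), DMF, 50 °C
Reagents that add atoms: TIPSCl, CC(C)[Si](Cl)(C(C)C)C(C)C
Why: phenol silylation; the hindered aryl TIPS ether survives the base, organolithium and Lewis-acid steps and is removed by fluoride at the end.

**Step 5**
Reactants: 6 L-valinol ((S)-2-amino-3-methylbutan-1-ol)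
Product: 7 (S)-4-isopropyloxazolidin-2-one
Conditions: (EtO)2CO, K2CO3 (cat.), 130 °C, distil off EtOH
Reagents that add atoms: diethyl carbonate, CCOC(=O)OCC
Why: N-acylation then intramolecular O-acylation (cyclic carbamate formation); the stereocentre is not involved.

**Step 6**
Reactants: 8 succinic anhydride
Product: 9 4-methoxy-4-oxobutanoic acid (monomethyl succinate)
Conditions: MeOH, reflux
Reagents that add atoms: methanol, CO
Why: methanolysis of the cyclic anhydride gives the half-ester cleanly.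

**Step 7**
Reactants: 9 monomethyl succinate; 7 (S)-4-isopropyloxazolidin-2-one
Product: 10 methyl 4-[(S)-4-isopropyl-2-oxooxazolidin-3-yl]-4-oxobutanoate
Conditions: PivCl, Et3N, THF, −20 °C; then 7, LiCl, −20 °C → rt
Reagents that add atoms: none
Why: N-acylation of the oxazolidinone by the mixed pivalic anhydride at its less hindered carbonyl (LiCl/Et3N activation).

**Step 8**
Reactants: 10 succinyl imide; 5 TIPS-protected syringaldehyde
Product: 11 (S)-3-{[(2S,3S)-2-(3,5-dimethoxy-4-TIPSO-phenyl)-5-oxotetrahydrofuran-3-yl]carbonyl}-4-isopropyloxazolidin-2-one (2,3-trans lactone)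
Conditions: Bu2BOTf, i-Pr2NEt, CH2Cl2, −78 → 0 °C; 5, −78 → 0 °C; pH 7 buffer/MeOH/H2O2; then PPTS (cat.), CH2Cl2, rt
Reagents that add atoms: none (MeOH is lost)
Why: Evans syn-aldol of the Z-boron enolate (imide enolised in preference to the ester) through a Zimmerman–Traxler chair controlled by the (S)-isopropyl group sets both new centres; the syn γ-hydroxy ester then lactonises to the 4,5-trans lactone.

**Step 9**
Reactants: 11 lactone imide
Product: 12 (2S,3S)-2-(3,5-dimethoxy-4-TIPSO-phenyl)-5-oxotetrahydrofuran-3-carboxylic acid (trans)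
Conditions: LiOH (2 equiv), 30 % H2O2 (6 equiv), THF/H2O 3:1, 0 °C; Na2SO3; HCl to pH 2
Reagents that add atoms: lithium hydroperoxide from LiOH/H2O2 (OO; supplies the acid OH oxygen)
Why: hydroperoxide cleaves the exocyclic imide carbonyl selectively (auxiliary 7 is recovered); acidification recloses any opened lactone, and trans is the thermodynamic isomer.

**Step 10**
Reactants: 12 lactone acid
Product: 13 (4R,5S)-5-(3,5-dimethoxy-4-TIPSO-phenyl)-4-(hydroxymethyl)dihydrofuran-2(3H)-one
Conditions: BH3·SMe2, THF, 0 °C → rt; MeOH quench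
Reagents that add atoms: none
Why: borane reduces the carboxylic acid (via the acyloxyborane) much faster than the lactone.

**Step 11**
Reactants: 13 hydroxymethyl lactone
Product: 14 (4R,5S)-5-(3,5-dimethoxy-4-TIPSO-phenyl)-4-[(triisopropylsilyloxy)methyl]dihydrofuran-2(3H)-one
Conditions: TIPSCl, imidazole, CH2Cl2, 0 °C → rt (directly on crude 13)
Reagents that add atoms: TIPSCl, CC(C)[Si](Cl)(C(C)C)C(C)C
Why: near-neutral silylation of the primary alcohol, done at once to prevent translactonisation.

**Step 12**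
Reactants: 14 lactone
Product: 15 (3R,4R,5S)-5-(3,5-dimethoxy-4-TIPSO-phenyl)-3-(hydroxymethyl)-4-[(triisopropylsilyloxy)methyl]dihydrofuran-2(3H)-one (all-trans)
Conditions: LDA (1.15 equiv), THF, −78 °C; CH2O (g, cracked paraformaldehyde), −78 → −40 °C; AcOH
Reagents that add atoms: formaldehyde, C=O
Why: aldol of the lactone lithium enolate with formaldehyde occurs anti to the adjacent C4 substituent, setting C3 trans.

**Step 13**
Reactants: 15 hydroxymethyl lactone
Product: 16 (3R,4R,5S)-5-(3,5-dimethoxy-4-TIPSO-phenyl)-3,4-bis[(triisopropylsilyloxy)methyl]dihydrofuran-2(3H)-one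
Conditions: TIPSOTf, 2,6-lutidine, CH2Cl2, −78 → 0 °C
Reagents that add atoms: TIPSOTf, CC(C)[Si](OS(=O)(=O)C(F)(F)F)(C(C)C)C(C)C
Why: non-basic silylation, so the base-sensitive α-(hydroxymethyl) lactone neither epimerises nor undergoes retro-aldol.

**Step 14**
Reactants: 17 resorcinol
Product: 18 1,3-dimethoxybenzene
Conditions: Me2SO4, K2CO3, acetone, reflux
Reagents that add atoms: dimethyl sulfate, COS(=O)(=O)OC
Why: Williamson O-methylation of both phenols.

**Step 15**
Reactants: 18 1,3-dimethoxybenzene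
Product: 19 2,6-dimethoxyphenol
Conditions: n-BuLi, TMEDA, THF, 0 °C → rt; B(OMe)3, −78 °C → rt; AcOH, 30 % H2O2, 0 °C → rt
Reagents that add atoms: hydrogen peroxide, OO (phenol oxygen)
Why: directed ortho-metalation at C2 between the two OMe groups, borylation, then oxidative C–B to C–O migration.

**Step 16**
Reactants: 19 2,6-dimethoxyphenol
Product: 20 4-bromo-2,6-dimethoxyphenol
Conditions: NBS (1.0 equiv), CH2Cl2, −40 → 0 °C
Reagents that add atoms: N-bromosuccinimide, O=C1CCC(=O)N1Br
Why: electrophilic bromination para to the free OH, the dominant director.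

**Step 17**
Reactants: 20 4-bromo-2,6-dimethoxyphenol
Product: 21 (4-bromo-2,6-dimethoxyphenoxy)triisopropylsilane
Conditions: TIPSCl, imidazole, DMF, 50 °C
Reagents that add atoms: TIPSCl, CC(C)[Si](Cl)(C(C)C)C(C)C
Why: phenol silylation gives a lithiation-compatible aryl bromide carrying the same protecting group as 16.

**Step 18 (fragment coupling)**
Reactants: 21 aryl bromide (1.3 equiv); 16 lactone
Product: 22 (3R,4R,5S)-2,5-bis(3,5-dimethoxy-4-TIPSO-phenyl)-3,4-bis[(triisopropylsilyloxy)methyl]tetrahydrofuran-2-ol (anomeric mixture, in equilibrium with the open γ-hydroxy ketone)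
Conditions: 21, t-BuLi (2.6 equiv), THF, −78 °C, 20 min; add 16, −78 °C, 1 h; aq NH4Cl at −78 °C
Reagents that add atoms: none
Why: Br/Li exchange, then a single 1,2-addition of the aryllithium to the lactone; the lithium lactolate is stable at −78 °C, which prevents over-addition, and the new centre is not yet defined.

**Step 19**
Reactants: 22 lactol
Product: 23 (2S,3R,4R,5S)-2,5-bis(3,5-dimethoxy-4-TIPSO-phenyl)-3,4-bis[(triisopropylsilyloxy)methyl]tetrahydrofuran (all-trans)
Conditions: Et3SiH (5 equiv), BF3·OEt2 (2 equiv), CH2Cl2, −78 → −40 °C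
Reagents that add atoms: none
Why: ionisation to the 2-aryl oxocarbenium ion and silane reduction by inside attack on the envelope places the new aryl trans to the C3 substituent; this all-trans isomer is also the thermodynamic one.

**Step 20**
Reactants: 23 tetra-TIPS tetrahydrofuran
Product: 24 Huazhongilexin, [(2S,3R,4R,5S)-2,5-bis(4-hydroxy-3,5-dimethoxyphenyl)tetrahydrofuran-3,4-diyl]dimethanol
Conditions: TBAF (6 equiv), AcOH (6 equiv), THF, 0 °C → rt
Reagents that add atoms: none
Why: fluoride cleaves all four Si–O bonds; buffering avoids phenoxide-driven quinone-methide opening of the benzylic ether, so no stereocentre is touched.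

## Compound list

1 | p-cresol | Cc1ccc(O)cc1 | starting material
2 | 4-hydroxybenzaldehyde | O=Cc1ccc(O)cc1 | intermediate
3 | 3,5-dibromo-4-hydroxybenzaldehyde | O=Cc1cc(Br)c(O)c(Br)c1 | intermediate
4 | syringaldehyde | COc1cc(C=O)cc(OC)c1O | intermediate
5 | 3,5-dimethoxy-4-(triisopropylsilyloxy)benzaldehyde | COc1cc(C=O)cc(OC)c1O[Si](C(C)C)(C(C)C)C(C)C | intermediate
6 | L-valinol | CC(C)[C@H](N)CO | starting material
7 | (S)-4-isopropyloxazolidin-2-one | CC(C)[C@H]1COC(=O)N1 | intermediate (auxiliary)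
8 | succinic anhydride | O=C1CCC(=O)O1 | starting material
9 | monomethyl succinate | COC(=O)CCC(=O)O | intermediate
10 | methyl 4-[(S)-4-isopropyl-2-oxooxazolidin-3-yl]-4-oxobutanoate | COC(=O)CCC(=O)N1[C@@H](C(C)C)COC1=O | intermediate
11 | (2S,3S)-trans lactone imide | COc1cc([C@H]2OC(=O)C[C@@H]2C(=O)N3[C@@H](C(C)C)COC3=O)cc(OC)c1O[Si](C(C)C)(C(C)C)C(C)C | intermediate
12 | (2S,3S)-2-aryl-5-oxotetrahydrofuran-3-carboxylic acid | COc1cc([C@H]2OC(=O)C[C@@H]2C(=O)O)cc(OC)c1O[Si](C(C)C)(C(C)C)C(C)C | intermediate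
13 | (4R,5S)-5-aryl-4-(hydroxymethyl)dihydrofuran-2(3H)-one | COc1cc([C@H]2OC(=O)C[C@@H]2CO)cc(OC)c1O[Si](C(C)C)(C(C)C)C(C)C | intermediate
14 | (4R,5S)-5-aryl-4-(TIPSO-methyl)dihydrofuran-2(3H)-one | COc1cc([C@H]2OC(=O)C[C@@H]2CO[Si](C(C)C)(C(C)C)C(C)C)cc(OC)c1O[Si](C(C)C)(C(C)C)C(C)C | intermediate
15 | (3R,4R,5S)-5-aryl-3-(hydroxymethyl)-4-(TIPSO-methyl)dihydrofuran-2(3H)-one | COc1cc([C@H]2OC(=O)[C@@H](CO)[C@@H]2CO[Si](C(C)C)(C(C)C)C(C)C)cc(OC)c1O[Si](C(C)C)(C(C)C)C(C)C | intermediate
16 | (3R,4R,5S)-5-aryl-3,4-bis(TIPSO-methyl)dihydrofuran-2(3H)-one | COc1cc([C@H]2OC(=O)[C@@H](CO[Si](C(C)C)(C(C)C)C(C)C)[C@@H]2CO[Si](C(C)C)(C(C)C)C(C)C)cc(OC)c1O[Si](C(C)C)(C(C)C)C(C)C | intermediate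
17 | resorcinol | Oc1cccc(O)c1 | starting material
18 | 1,3-dimethoxybenzene | COc1cccc(OC)c1 | intermediate
19 | 2,6-dimethoxyphenol | COc1cccc(OC)c1O | intermediate
20 | 4-bromo-2,6-dimethoxyphenol | COc1cc(Br)cc(OC)c1O | intermediate
21 | (4-bromo-2,6-dimethoxyphenoxy)triisopropylsilane | COc1cc(Br)cc(OC)c1O[Si](C(C)C)(C(C)C)C(C)C | intermediate
22 | (3R,4R,5S)-2,5-diaryl-3,4-bis(TIPSO-methyl)tetrahydrofuran-2-ol (anomeric mixture) | COc1cc([C@H]2OC(O)(c3cc(OC)c(O[Si](C(C)C)(C(C)C)C(C)C)c(OC)c3)[C@@H](CO[Si](C(C)C)(C(C)C)C(C)C)[C@@H]2CO[Si](C(C)C)(C(C)C)C(C)C)cc(OC)c1O[Si](C(C)C)(C(C)C)C(C)C | intermediate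
23 | (2S,3R,4R,5S)-2,5-diaryl-3,4-bis(TIPSO-methyl)tetrahydrofuran | COc1cc([C@H]2O[C@H](c3cc(OC)c(O[Si](C(C)C)(C(C)C)C(C)C)c(OC)c3)[C@@H](CO[Si](C(C)C)(C(C)C)C(C)C)[C@@H]2CO[Si](C(C)C)(C(C)C)C(C)C)cc(OC)c1O[Si](C(C)C)(C(C)C)C(C)C | intermediate
24 | Huazhongilexin | COc1cc([C@H]2O[C@H](c3cc(OC)c(O)c(OC)c3)[C@@H](CO)[C@@H]2CO)cc(OC)c1O | target

("aryl" in 11–16, 22 and 23 = 3,5-dimethoxy-4-(triisopropylsilyloxy)phenyl.)

## Summary

Total step count: 20.

Longest linear sequence: 13 steps (1 → 2 → 3 → 4 → 5, then steps 8–13 to lactone 16, then steps 18–20).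

Steps most likely to fail:

1. **Step 18** (aryllithium addition to the hindered, α-branched lactone; risks are enolisation, β-silyloxide elimination and over-addition). Fallback: open 16 to the Weinreb amide (MeNHOMe·HCl/Me2AlCl), cap the benzylic OH as a TES ether, add the aryllithium to give the ketone, reduce with NaBH4 and close the ring by acid-mediated SN1 cyclodehydration of the 1,4-diol.
2. **Step 19** (stereoselectivity of the oxocarbenium reduction, or over-reduction of the benzylic C–O bond). Fallback: reduce 22 in its open hydroxy-ketone form with NaBH4 to the 1,4-diaryl-1,4-diol and cyclise with MsCl/Et3N or CSA; equilibration through the benzylic cation converges on the all-trans ring.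
3. **Step 12** (aldol with gaseous formaldehyde: modest yield, retro-aldol or bis-addition). Fallback: C-alkylate the enolate of 14 with benzyloxymethyl chloride, hydrogenolyse the benzyl ether at this lactone stage (before any diaryl-THF exists) and silylate to reach 16.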